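**Plan**
- Retrosynthesis: the silyl ethers come off last; the C2–C1' bond is cut (enantioselective rhodium 1,4-arylation of a chromone); ring C is opened at O1–C2 and C2–C3 (formamide acetal on a 2-hydroxyacetophenone); ring A is cut at C7–C8 and C4a–C8a (a tert-butoxyacetylide plus a 2-pyranone); finally the C6–CH2 bond is cut (Negishi coupling of the side-chain zinc reagent with a 3-bromopyranone).
- Forward order: side-chain iodide, then the 3-alkyl-4-methoxy-6-methyl-2-pyranone, then ring A by ring transformation, then ring C (chromone), then ring B at C2, then global desilylation.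
- Enabling feature: in the acetophenone form of ring A, the atoms C3 (as a methyl), C4, C4a, C5–OMe, C6 with its side chain and C7 with its oxygen are the 6-methyl, C6, C5, C4–OMe, C3 and C2 of a 2-pyranone. Only C8 and C8a are missing; the two acetylide carbons supply them and the acetylide oxygen becomes O1.
- Stereochemistry: the side-chain centre comes from an Evans hydroxymethylation directed by (R)-4-benzyloxazolidinone; C2 comes from the chiral diene ligand in the rhodium arylation.

Key step: step 9

Assumption: the (S,S) diene ligand is taken to give 2S by analogy with cyclic enones; the (R,R) ligand would be used if a model chromone shows the opposite sense.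

Shorthand: SC = (2S)-5-methyl-2-[2-(triethylsilyloxy)propan-2-yl]hex-4-en-1-yl (the TES-protected side chain); TBS = tert-butyldimethylsilyl; TES = triethylsilyl. In the iodide and the zinc reagent the same spatial arrangement carries the descriptor R, because iodine and zinc outrank oxygen.

Step 1
Reactants: 1 5-methylhex-4-enoic acid; 2 (R)-4-benzyl-1,3-oxazolidin-2-one
Product: 4 (4R)-4-benzyl-3-(5-methylhex-4-enoyl)-1,3-oxazolidin-2-one, via mixed pivalic anhydride 3 (not isolated)
Conditions: PivCl, Et3N, THF, −20 → 0 °C; then LiCl, 2, 23 °C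
Reagents that add atoms: none
Why: Evans imide formation, in which the LiCl/Et3N-activated oxazolidinone is N-acylated at the less hindered carbonyl of the mixed anhydride.

Step 2
Reactants: 4
Product: 6 (4R)-4-benzyl-3-[(2S)-2-(hydroxymethyl)-5-methylhex-4-enoyl]-1,3-oxazolidin-2-one, via titanium enolate 5 (not isolated)
Conditions: TiCl4, iPr2NEt, CH2Cl2, 0 °C; 1,3,5-trioxane, TiCl4, 0 °C; then H2O
Reagents that add atoms: 1,3,5-trioxane, C1OCOCO1
Why: Evans titanium-enolate hydroxymethylation, in which the chelated Z-enolate takes up activated formaldehyde on the face opposite the benzyl group of the (R)-auxiliary and so sets the 2S centre; the enolate should react well before the trisubstituted alkene when trioxane is kept near one equivalent.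

Step 3
Reactants: 6
Product: 7 methyl (2S)-2-(hydroxymethyl)-5-methylhex-4-enoate
Conditions: Sm(OTf)3 (cat.), MeOH, 23 °C
Reagents that add atoms: methanol, CO
Why: Lewis-acid-catalysed imide-to-ester transesterification, in which samarium chelation directs methanol to the exocyclic carbonyl under neutral conditions that should not epimerise the α-centre.

Step 4
Reactants: 7
Product: 8 (2S)-2-(2-hydroxypropan-2-yl)-5-methylhex-4-en-1-ol
Conditions: MeMgBr (3.5 equiv), THF, 0 → 23 °C; aq. NH4Cl
Reagents that add atoms: methylmagnesium bromide, C[Mg]Br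
Why: double Grignard addition to the ester after deprotonation of the hydroxyl; addition to the transient methyl ketone is faster than its enolisation, so the adjacent centre should be kept.

Step 5
Reactants: 8
Product: 9 (3R)-3-(iodomethyl)-2,6-dimethylhept-5-en-2-ol
Conditions: I2, PPh3, imidazole, CH2Cl2, 0 °C
Reagents that add atoms: iodine, II
Why: Appel-type (Garegg–Samuelsson) iodination, which activates only the primary alcohol because the tertiary one is too hindered to form the alkoxyphosphonium salt.

Step 6
Reactants: 9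
Product: 10 triethyl{[(3R)-3-(iodomethyl)-2,6-dimethylhept-5-en-2-yl]oxy}silane
Conditions: TESOTf, 2,6-lutidine, CH2Cl2, −78 → 0 °C
Reagents that add atoms: triethylsilyl trifluoromethanesulfonate, CC[Si](CC)(CC)OS(=O)(=O)C(F)(F)F
Why: silylation of a tertiary alcohol with a silyl triflate and a hindered base, conditions to which the iodide and the alkene are inert.

Step 7
Reactants: 11 4-methoxy-6-methyl-2H-pyran-2-one
Product: 12 3-bromo-4-methoxy-6-methyl-2H-pyran-2-one
Conditions: NBS, CH2Cl2, dark, 23 °C
Reagents that add atoms: N-bromosuccinimide, O=C1CCC(=O)N1Br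
Why: electrophilic bromination at C3, the enol-ether carbon between the lactone carbonyl and the methoxy group and the most nucleophilic position of the ring.

Step 8
Reactants: 10; 12
Product: 14 4-methoxy-6-methyl-3-SC-2H-pyran-2-one, via alkylzinc iodide 13 (not isolated)
Conditions: Zn, LiCl, THF, 40 °C (BrCH2CH2Br, TMSCl activation); then 12, Pd(OAc)2 (cat.), SPhos, THF, 50 °C
Reagents that add atoms: none
Why: Negishi sp3–sp2 cross-coupling, in which LiCl-assisted zinc insertion gives a primary alkylzinc that tolerates the lactone and a bulky biarylphosphine suppresses β-hydride elimination; the stereocentre β to zinc takes no part.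

Step 9
Reactants: 14; 15 tert-butyl ethynyl ether
Product: 19 1-[6-tert-butoxy-4-hydroxy-2-methoxy-3-SC-phenyl]ethan-1-one, via lithium tert-butoxyacetylide 16 (not isolated), via dichlorocerium tert-butoxyacetylide 17 (not isolated), via ring-opened alkynone enolate 18 (not isolated)
Conditions: 15, n-BuLi, THF, −78 °C; CeCl3, −78 °C; 14, −78 → 23 °C; aq. NH4Cl
Reagents that add atoms: none
Why: Proposed new method: the weakly basic cerium acetylide should add to the lactone carbonyl (forming C7–C8), and the tetrahedral alkoxide should expel the ring oxygen as a methyl-ketone enolate whose α-carbon then attacks the alkoxy-bearing alkyne carbon (forming C4a–C8a), a proton shift giving the phenoxide. The closest known reaction types are the carbanion-induced ring transformation of 2-pyranones into benzenes and the base-mediated 6-endo-dig cyclisation of enolates and phenoxides onto alkynones. Ring A closes in the 6-endo-dig mode. No stereocentre is formed, and the side-chain centre is remote and untouched. The step needs carbonyl addition to win over deprotonation of the 6-methyl group and attack at C4 or C6; the organocerium reagent at −78 °C and the fact that the lactone is the only carbonyl group should secure this, and the ring-opened ketone is a vinylogous enolate that resists a second addition. The cis geometry inherited from the pyranone C3=C4 bond holds the enolate carbon next to the alkynone, so carbon closure gives the six-membered ring, whereas oxygen closure would need an eight-membered ring.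

Step 10
Reactants: 19
Product: 20 1-[6-tert-butoxy-4-(tert-butyldimethylsilyloxy)-2-methoxy-3-SC-phenyl]ethan-1-one
Conditions: TBSCl, imidazole, DMF, 23 °C
Reagents that add atoms: tert-butyldimethylsilyl chloride, CC(C)(C)[Si](C)(C)Cl
Why: standard imidazole-promoted silylation of the only free hydroxyl, so that no acidic phenol is present in the next Lewis-acid step.

Step 11
Reactants: 20
Product: 21 1-[4-(tert-butyldimethylsilyloxy)-6-hydroxy-2-methoxy-3-SC-phenyl]ethan-1-one
Conditions: ZnBr2, CH2Cl2, 0 → 23 °C
Reagents that add atoms: none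
Why: chelation-assisted Lewis-acid cleavage of a tert-butyl ether (E1 loss of isobutene), in which zinc bridges the acetyl and ether oxygens; the methyl and silyl ethers cannot ionise in this way.

Step 12
Reactants: 21
Product: 23 7-(tert-butyldimethylsilyloxy)-5-methoxy-6-SC-4H-chromen-4-one, via enaminone 22 (not isolated)
Conditions: Me2NCH(OMe)2, toluene, 90 °C; then AcOH, 60 °C
Reagents that add atoms: N,N-dimethylformamide dimethyl acetal, COC(OC)N(C)C
Why: enaminone chromone synthesis, in which the methyl ketone condenses with the formamide acetal and the chelated phenol then closes ring C by acid-promoted conjugate addition and loss of dimethylamine.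

Step 13
Reactants: 24 4-bromoresorcinol
Product: 25 1-bromo-2,4-bis(tert-butyldimethylsilyloxy)benzene
Conditions: TBSCl, imidazole, DMF, 23 °C
Reagents that add atoms: tert-butyldimethylsilyl chloride, CC(C)(C)[Si](C)(C)Cl
Why: standard bis-silylation of the two phenols, which gives ring B the same fluoride-labile protection as the rest of the molecule.

Step 14
Reactants: 25
Product: 28 [2,4-bis(tert-butyldimethylsilyloxy)phenyl]boronic acid, via aryllithium 26 (not isolated), via lithium triisopropyl borate complex 27 (not isolated)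
Conditions: B(OiPr)3, THF, −78 °C, n-BuLi added last (in situ quench); aq. NH4Cl
Reagents that add atoms: triisopropyl borate, CC(C)OB(OC(C)C)OC(C)C; water, O
Why: bromine–lithium exchange with immediate borate trapping followed by hydrolysis; the low temperature and in situ trapping should prevent oxygen-to-carbon silyl migration in the ortho-siloxy aryllithium.

Step 15
Reactants: 23; 28
Product: 29 (2S)-2-[2,4-bis(tert-butyldimethylsilyloxy)phenyl]-7-(tert-butyldimethylsilyloxy)-5-methoxy-6-SC-2,3-dihydro-4H-chromen-4-one
Conditions: [RhCl(C2H4)2]2 (cat.), (S,S)-2,5-diphenylbicyclo[2.2.2]octa-2,5-diene, KOH (0.2 equiv), toluene/H2O, 40 °C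
Reagents that add atoms: none
Why: Hayashi–Miyaura asymmetric 1,4-addition to a chromone, in which the aryl-rhodium species adds across C2=C3 and the chiral diene selects the enone face that leads to 2S, water then protonating the rhodium enolate.

Step 16
Reactants: 29
Product: 30 (2S)-2-(2,4-dihydroxyphenyl)-7-hydroxy-6-[(2S)-2-(2-hydroxypropan-2-yl)-5-methylhex-4-en-1-yl]-5-methoxy-2,3-dihydro-4H-chromen-4-one
Conditions: HF·pyridine, pyridine, THF, 0 → 23 °C
Reagents that add atoms: none
Why: fluoride-mediated cleavage of all four silyl ethers in a buffered, weakly acidic medium, which avoids the phenoxide-triggered retro-oxa-Michael opening that would epimerise C2 and is too mild to ionise the tertiary alcohol or protonate the alkene.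

**Compound list**
1 | 5-methylhex-4-enoic acid | CC(C)=CCCC(=O)O | starting material
2 | (R)-4-benzyl-1,3-oxazolidin-2-one | O=C1N[C@H](Cc2ccccc2)CO1 | starting material
3 | 5-methylhex-4-enoic pivalic anhydride (formed in the flask) | CC(C)=CCCC(=O)OC(=O)C(C)(C)C | intermediate
4 | (4R)-4-benzyl-3-(5-methylhex-4-enoyl)-1,3-oxazolidin-2-one | CC(C)=CCCC(=O)N1[C@H](Cc2ccccc2)COC1=O | intermediate
5 | trichlorotitanium (Z)-enolate of 4 (formed in the flask) | CC(C)=CC/C=C(\O[Ti](Cl)(Cl)Cl)N1[C@H](Cc2ccccc2)COC1=O | intermediate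
6 | (4R)-4-benzyl-3-[(2S)-2-(hydroxymethyl)-5-methylhex-4-enoyl]-1,3-oxazolidin-2-one | O=C([C@H](CO)CC=C(C)C)N1[C@H](Cc2ccccc2)COC1=O | intermediate
7 | methyl (2S)-2-(hydroxymethyl)-5-methylhex-4-enoate | COC(=O)[C@H](CO)CC=C(C)C | intermediate
8 | (2S)-2-(2-hydroxypropan-2-yl)-5-methylhex-4-en-1-ol | OC[C@H](CC=C(C)C)C(C)(C)O | intermediate
9 | (3R)-3-(iodomethyl)-2,6-dimethylhept-5-en-2-ol | IC[C@H](CC=C(C)C)C(C)(C)O | intermediate
10 | triethyl{[(3R)-3-(iodomethyl)-2,6-dimethylhept-5-en-2-yl]oxy}silane | IC[C@H](CC=C(C)C)C(C)(C)O[Si](CC)(CC)CC | intermediate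
11 | 4-methoxy-6-methyl-2H-pyran-2-one | COc1cc(C)oc(=O)c1 | starting material
12 | 3-bromo-4-methoxy-6-methyl-2H-pyran-2-one | COc1cc(C)oc(=O)c1Br | intermediate
13 | iodo{(2R)-5-methyl-2-[2-(triethylsilyloxy)propan-2-yl]hex-4-en-1-yl}zinc (formed in the flask) | I[Zn]C[C@H](CC=C(C)C)C(C)(C)O[Si](CC)(CC)CC | intermediate
14 | 4-methoxy-6-methyl-3-{(2S)-5-methyl-2-[2-(triethylsilyloxy)propan-2-yl]hex-4-en-1-yl}-2H-pyran-2-one | COc1cc(C)oc(=O)c1C[C@H](CC=C(C)C)C(C)(C)O[Si](CC)(CC)CC | intermediate
15 | tert-butyl ethynyl ether | C#COC(C)(C)C | starting material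
16 | lithium tert-butoxyacetylide (formed in the flask) | [Li]C#COC(C)(C)C | intermediate
17 | dichlorocerium tert-butoxyacetylide (formed in the flask) | Cl[Ce](Cl)C#COC(C)(C)C | intermediate
18 | ring-opened alkynone enolate, dichlorocerium (2Z,4E)-dienolate (formed in the flask) | Cl[Ce](Cl)O/C(C)=C\C(OC)=C(/C(=O)C#COC(C)(C)C)C[C@H](CC=C(C)C)C(C)(C)O[Si](CC)(CC)CC | intermediate
19 | 1-[6-tert-butoxy-4-hydroxy-2-methoxy-3-SC-phenyl]ethan-1-one | CC(=O)c1c(OC(C)(C)C)cc(O)c(C[C@H](CC=C(C)C)C(C)(C)O[Si](CC)(CC)CC)c1OC | intermediate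
20 | 1-[6-tert-butoxy-4-(tert-butyldimethylsilyloxy)-2-methoxy-3-SC-phenyl]ethan-1-one | CC(=O)c1c(OC(C)(C)C)cc(O[Si](C)(C)C(C)(C)C)c(C[C@H](CC=C(C)C)C(C)(C)O[Si](CC)(CC)CC)c1OC | intermediate
21 | 1-[4-(tert-butyldimethylsilyloxy)-6-hydroxy-2-methoxy-3-SC-phenyl]ethan-1-one | CC(=O)c1c(O)cc(O[Si](C)(C)C(C)(C)C)c(C[C@H](CC=C(C)C)C(C)(C)O[Si](CC)(CC)CC)c1OC | intermediate
22 | (E)-3-(dimethylamino)-1-[4-(tert-butyldimethylsilyloxy)-6-hydroxy-2-methoxy-3-SC-phenyl]prop-2-en-1-one (formed in the flask) | CN(C)/C=C/C(=O)c1c(O)cc(O[Si](C)(C)C(C)(C)C)c(C[C@H](CC=C(C)C)C(C)(C)O[Si](CC)(CC)CC)c1OC | intermediate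
23 | 7-(tert-butyldimethylsilyloxy)-5-methoxy-6-SC-4H-chromen-4-one | COc1c(C[C@H](CC=C(C)C)C(C)(C)O[Si](CC)(CC)CC)c(O[Si](C)(C)C(C)(C)C)cc2occc(=O)c12 | intermediate
24 | 4-bromoresorcinol | Oc1ccc(Br)c(O)c1 | starting material
25 | 1-bromo-2,4-bis(tert-butyldimethylsilyloxy)benzene | CC(C)(C)[Si](C)(C)Oc1ccc(Br)c(O[Si](C)(C)C(C)(C)C)c1 | intermediate
26 | [2,4-bis(tert-butyldimethylsilyloxy)phenyl]lithium (formed in the flask) | [Li]c1ccc(O[Si](C)(C)C(C)(C)C)cc1O[Si](C)(C)C(C)(C)C | intermediate
27 | lithium [2,4-bis(tert-butyldimethylsilyloxy)phenyl]triisopropoxyborate (formed in the flask) | [Li+].CC(C)O[B-](OC(C)C)(OC(C)C)c1ccc(O[Si](C)(C)C(C)(C)C)cc1O[Si](C)(C)C(C)(C)C | intermediate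
28 | [2,4-bis(tert-butyldimethylsilyloxy)phenyl]boronic acid | OB(O)c1ccc(O[Si](C)(C)C(C)(C)C)cc1O[Si](C)(C)C(C)(C)C | intermediate
29 | (2S)-2-[2,4-bis(tert-butyldimethylsilyloxy)phenyl]-7-(tert-butyldimethylsilyloxy)-5-methoxy-6-SC-2,3-dihydro-4H-chromen-4-one | COc1c(C[C@H](CC=C(C)C)C(C)(C)O[Si](CC)(CC)CC)c(O[Si](C)(C)C(C)(C)C)cc2c1C(=O)C[C@@H](c1ccc(O[Si](C)(C)C(C)(C)C)cc1O[Si](C)(C)C(C)(C)C)O2 | intermediate
30 | (2S)-2-(2,4-dihydroxyphenyl)-7-hydroxy-6-[(2S)-2-(2-hydroxypropan-2-yl)-5-methylhex-4-en-1-yl]-5-methoxy-2,3-dihydro-4H-chromen-4-one | COc1c(C[C@H](CC=C(C)C)C(C)(C)O)c(O)cc2c1C(=O)C[C@@H](c1ccc(O)cc1O)O2 | target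

**Step count**
Total: 16 steps. Longest linear sequence: 13 steps (steps 1–6, 8–12, 15, 16).

**Steps most likely to fail**

1. Step 9. The acetylide may deprotonate the 6-methyl group or attack C4 or C6 instead of the lactone carbonyl. The ring-opened enolate may also fail to close, or the alkoxyalkyne may lose isobutene before closure. The fallback uses known chemistry and installs the side chain on a preformed chromone. It sets out from iodide 10, taken as its zinc reagent 13, and comes back at chromone 23. Commercial 5,7-dihydroxychromone would be silylated at the non-chelated hydroxyl (TBSCl, imidazole) to 7-(tert-butyldimethylsilyloxy)-5-hydroxy-4H-chromen-4-one F1. Iodination ortho to the chelated hydroxyl (BnMe3N·ICl2, CaCO3) would give 7-(tert-butyldimethylsilyloxy)-5-hydroxy-6-iodo-4H-chromen-4-one F2. O-Methylation (MeI, Ag2O) would give 7-(tert-butyldimethylsilyloxy)-6-iodo-5-methoxy-4H-chromen-4-one F3. Negishi coupling of F3 with 13 (Pd(OAc)2, SPhos) would then give 23.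

2. Step 15. Carbometalation of the electron-rich 5-alkoxychromone by a hindered ortho-siloxy aryl-rhodium species may be slow, so that protodeboronation takes over. Facial selectivity may be poor, or silyl groups may be lost in the aqueous base. The fallback sets out from acetophenone 21 and comes back at 29. Claisen–Schmidt condensation of 21 (LiN(SiMe3)2, THF) with 2,4-bis(tert-butyldimethylsilyloxy)benzaldehyde F4, made from 2,4-dihydroxybenzaldehyde with TBSCl and imidazole, would give the 2'-hydroxychalcone F5. Oxa-Michael ring closure of F5 under a cinchona-derived thiourea catalyst would give 29. The (2R)-epimer of 29 F6 formed alongside is a diastereomer because of the side-chain centre; it would be removed by preparative HPLC on a chiral phase and returned to F5 by base-induced ring opening.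

3. Step 11. The Lewis acid may remove the tertiary TES ether or start acid-induced reactions at the trisubstituted alkene, and the tert-butyl cation may alkylate the electron-rich ring. The fallback sets out from 20 and comes back at 23, merging ether cleavage with ring closure. Treating 20 with Me2NCH(OMe)2 while the tert-butyl group is still in place would give the tert-butoxy enaminone F7. Mild acid (pyridinium p-toluenesulfonate, toluene, 80 °C) should then trigger a dealkylative cyclisation: the ether oxygen adds to the protonated enaminone, and isobutene and then dimethylamine are lost, giving chromone 23 directly.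

**Further compounds**
F1 | step 9 | 7-(tert-butyldimethylsilyloxy)-5-hydroxy-4H-chromen-4-one | O=c1ccoc2cc(O[Si](C)(C)C(C)(C)C)cc(O)c12
F2 | step 9 | 7-(tert-butyldimethylsilyloxy)-5-hydroxy-6-iodo-4H-chromen-4-one | O=c1ccoc2cc(O[Si](C)(C)C(C)(C)C)c(I)c(O)c12
F3 | step 9 | 7-(tert-butyldimethylsilyloxy)-6-iodo-5-methoxy-4H-chromen-4-one | COc1c(I)c(O[Si](C)(C)C(C)(C)C)cc2occc(=O)c12
F4 | step 15 | 2,4-bis(tert-butyldimethylsilyloxy)benzaldehyde | O=Cc1ccc(O[Si](C)(C)C(C)(C)C)cc1O[Si](C)(C)C(C)(C)C
F5 | step 15 | (E)-3-[2,4-bis(tert-butyldimethylsilyloxy)phenyl]-1-[4-(tert-butyldimethylsilyloxy)-6-hydroxy-2-methoxy-3-SC-phenyl]prop-2-en-1-one | COc1c(C[C@H](CC=C(C)C)C(C)(C)O[Si](CC)(CC)CC)c(O[Si](C)(C)C(C)(C)C)cc(O)c1C(=O)/C=C/c1ccc(O[Si](C)(C)C(C)(C)C)cc1O[Si](C)(C)C(C)(C)C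
F6 | step 15 | (2R)-epimer of 29 | COc1c(C[C@H](CC=C(C)C)C(C)(C)O[Si](CC)(CC)CC)c(O[Si](C)(C)C(C)(C)C)cc2c1C(=O)C[C@H](c1ccc(O[Si](C)(C)C(C)(C)C)cc1O[Si](C)(C)C(C)(C)C)O2
F7 | step 11 | (E)-3-(dimethylamino)-1-[6-tert-butoxy-4-(tert-butyldimethylsilyloxy)-2-methoxy-3-SC-phenyl]prop-2-en-1-one | CN(C)/C=C/C(=O)c1c(OC(C)(C)C)cc(O[Si](C)(C)C(C)(C)C)c(C[C@H](CC=C(C)C)C(C)(C)O[Si](CC)(CC)CC)c1OC
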